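Cuts: the polyene is cut at C11=C12 (last Wittig), C11'=C12' (Wittig on the C10 dialdehyde), C7=C8 (Horner–Wadsworth–Emmons) and C6'–C7' (Sonogashira). In ring B the C5–O bond is traced back to a 5,6-epoxide.
Enabling feature: in ring B the hydroxyls on the adjacent, fully substituted C5 and C6 are trans, and C7 on C6 is cis to O5. An acyl oxygen hung on O7 can therefore reach C5 anti to an epoxide oxygen that stays behind as O6.
Forward order: both carbocycles are bought, and the only ring closed is a temporary 1,3-dioxan-2-one (closed in step 4, opened in step 5). The ring B C10 aldehyde plus C5 gives a C15 dienal; the ring A triflate plus a C6 enynol gives a C15 salt, the C10 dialdehyde extends it to a C25 salt, and C25 + C15 gives C40.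
Stereochemistry: C6 and, after one inversion, C5 come from a Sharpless epoxidation with L-(+)-diethyl tartrate, and C3' comes from (4R,6R)-actinol. Alkene geometry comes from E building blocks, an E-selective phosphonate and a trialkylphosphonium ylide.
Ring B enters every olefination as the aldehyde, so no carbanion is ever conjugated with the C6–O bond, and the epoxide is opened before any polyene exists.

Key step: step 4

Assumption: carotenoid locants are used with ring B (diol ring) unprimed and ring A (acetylenic ring) primed, and (4R,6R)-actinol, (E)-3-methylpent-2-en-4-yn-1-ol and the C10 dialdehyde are taken as purchasable carotenoid and vitamin A building blocks.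

Step 1
Reactants: 1 β-cyclocitral
Product: 2 β-cyclogeraniol
Conditions: NaBH4, MeOH, 0 °C
Reagents that add atoms: none
Why: Borohydride 1,2-reduction of an enal whose β-carbon is tetrasubstituted and shielded, so conjugate reduction should not compete and no stereocentre is formed.

Step 2
Reactants: 2 β-cyclogeraniol; 3 tert-butyl hydroperoxide
Product: 4 (5S,6S)-5,6-epoxy-β-cyclogeraniol = [(1S,6S)-2,2,6-trimethyl-7-oxabicyclo[4.1.0]heptan-1-yl]methanol
Conditions: Ti(OiPr)4 (0.2 equiv), L-(+)-diethyl tartrate (0.25 equiv), t-BuOOH (2 equiv, decane), 4 Å sieves, CH2Cl2, −20 °C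
Reagents that add atoms: tert-butyl hydroperoxide CC(C)(C)OO
Why: Sharpless asymmetric epoxidation, in which the titanium tartrate complex binds O7 and passes the peroxide oxygen to one face of the tetrasubstituted C5=C6 bond; the (R,R)-tartrate, which makes the carbinol-bearing carbon S in geraniol-type primary allylic alcohols, should set 6S and, through the obligatory cis ring fusion, 5S.

Step 3
Reactants: 4 epoxy alcohol; 5 di-tert-butyl dicarbonate
Product: 6 tert-butyl [(1S,6S)-2,2,6-trimethyl-7-oxabicyclo[4.1.0]heptan-1-yl]methyl carbonate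
Conditions: Boc2O (1.5 equiv), 1-methylimidazole (0.2 equiv), toluene, 0 °C → rt
Reagents that add atoms: di-tert-butyl dicarbonate CC(C)(C)OC(=O)OC(=O)OC(C)(C)C
Why: Nucleophile-catalysed O-tert-butoxycarbonylation of a primary neopentyl alcohol under non-acidic conditions, which the acid-labile tetrasubstituted epoxide should survive unchanged.

Step 4
Reactants: 6 epoxy tert-butyl carbonate
Product: 8 cis-fused cyclic carbonate (4aS,8aR)-4a-hydroxy-5,5,8a-trimethylhexahydro-4H-benzo[d][1,3]dioxin-2-one, via dioxanylium borate zwitterion 7 (not isolated)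
Conditions: BF3·OEt2 (0.5 equiv), CH2Cl2, −78 → −40 °C; aq NaHCO3
Reagents that add atoms: none
Why: BF3 coordinates the epoxide oxygen, the C5–O bond lengthens because C5 is the tertiary centre without an electron-withdrawing neighbour, and the carbonyl oxygen of the O7 carbonate attacks C5 from the face opposite the departing oxygen to give ion 7, which sheds isobutene and a proton to leave 8 and free BF3. The closest known reaction type is the Lewis-acid-promoted cyclisation of epoxy alcohol tert-butyl carbonates to cyclic carbonates, also used to terminate epoxide-opening cascades. The only ring closed is the temporary 1,3-dioxan-2-one, formed in a 6-endo-tet mode with respect to the epoxide and cis-fused to ring B, which costs no strain because C7 already stands on the face anti to the epoxide oxygen. C5 is the one new stereocentre: it is inverted (S in 6, R in 8) under control of the epoxide configuration and of the short tether, which reaches C5 only from that face, while C6 keeps its oxygen and its spatial arrangement. The step needs attack at C5 rather than 5-exo attack at C6, and this is secured by the inductive destabilisation of charge at C6 by the C7–O bond, by the screening of C6 by the C1 gem-dimethyl group and by the cost of inverting a carbon locked between two quaternary neighbours. Low temperature and the internal trap should hold ring contraction, alkyl or hydride shifts and proton loss in check, and no polyene is present that could divert the epoxide to a furanoid.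

Step 5
Reactants: 8 cyclic carbonate
Product: 9 (1S,2R)-1-(hydroxymethyl)-2,6,6-trimethylcyclohexane-1,2-diol
Conditions: K2CO3 (0.2 equiv), MeOH, rt
Reagents that add atoms: none
Why: Base-catalysed transesterification (carbonate methanolysis) breaks only acyl C–O bonds, so O5, O6 and O7 stay on their carbons and both stereocentres are untouched.

Step 6
Reactants: 9 triol
Product: 10 (1R,2R)-1,2-dihydroxy-2,6,6-trimethylcyclohexane-1-carbaldehyde
Conditions: IBX (1.5 equiv), DMSO, rt
Reagents that add atoms: none
Why: IBX oxidation, in which the pentavalent iodine reagent can oxidise only the primary C7 carbinol, leaves tertiary hydroxyls alone and takes 1,2-diols to α-hydroxy carbonyl compounds without glycol cleavage.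

Step 7
Reactants: 10 dihydroxy aldehyde; 11 ethyl (2E)-4-(diethoxyphosphoryl)-3-methylbut-2-enoate
Product: 13 ethyl (2E,4E)-5-[(1R,2R)-1,2-dihydroxy-2,6,6-trimethylcyclohexyl]-3-methylpenta-2,4-dienoate, via lithiated phosphonate 12 (not isolated)
Conditions: 11 (2.5 equiv), n-BuLi (2.4 equiv), DMPU, THF, −78 °C; then 10, −78 °C → rt
Reagents that add atoms: ethyl (2E)-4-(diethoxyphosphoryl)-3-methylbut-2-enoate CCOC(=O)/C=C(C)/CP(=O)(OCC)OCC
Why: Horner–Wadsworth–Emmons olefination with the vinylogous C5 phosphonate, whose stabilised anion is too weak a base to form the C5 or C6 alkoxide that retro-aldol or α-ketol pathways would need; reversible addition to the hindered aldehyde favours the E C7=C8 bond and the lithium/DMPU protocol best keeps C9=C10 E.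

Step 8
Reactants: 13 dienoate
Product: 14 (1R,2R)-1-[(1E,3E)-5-hydroxy-3-methylpenta-1,3-dien-1-yl]-2,6,6-trimethylcyclohexane-1,2-diol
Conditions: iBu2AlH (5 equiv), CH2Cl2, −78 → 0 °C; aq potassium sodium tartrate
Reagents that add atoms: none
Why: Aluminium hydride 1,2-reduction of a dienoate to the dienol, with extra hydride consumed by the two hydroxyls that return on work-up, leaves both alkenes and their geometry intact.

Step 9
Reactants: 14 dienol
Product: 15 (2E,4E)-5-[(1R,2R)-1,2-dihydroxy-2,6,6-trimethylcyclohexyl]-3-methylpenta-2,4-dienal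
Conditions: IBX (1.3 equiv), DMSO–THF, rt
Reagents that add atoms: none
Why: IBX oxidation again, preferred to MnO2 because the latter can cleave ditertiary glycols, and fast enough on the primary dienylic alcohol at room temperature to avoid E/Z leakage.

Step 10
Reactants: 16 (4R,6R)-actinol = (4R,6R)-4-hydroxy-2,2,6-trimethylcyclohexanone
Product: 17 (4R,6R)-4-(tert-butyldimethylsilyloxy)-2,2,6-trimethylcyclohexanone
Conditions: TBSCl, imidazole, DMF, rt
Reagents that add atoms: tert-butyldimethylsilyl chloride CC(C)(C)[Si](C)(C)Cl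
Why: Standard silyl ether formation masks the only hydroxyl so that it cannot be sulfonylated in the next step, and neither stereocentre is affected.

Step 11
Reactants: 17 silyloxy ketone
Product: 19 (4R)-4-(tert-butyldimethylsilyloxy)-2,6,6-trimethylcyclohex-1-en-1-yl trifluoromethanesulfonate, via lithium enolate 18 (not isolated)
Conditions: LiN(iPr)2, THF, −78 °C; PhNTf2, −78 °C → rt
Reagents that add atoms: N-phenylbis(trifluoromethanesulfonimide) O=S(=O)(N(c1ccccc1)S(=O)(=O)C(F)(F)F)C(F)(F)F
Why: Enolate O-triflation, where the quaternary C2 allows deprotonation only at C6, which erases that stereocentre by design and gives a single tetrasubstituted enol triflate, while the silyl ether at the later C3' lies too far from the enolate to be eliminated.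

Step 12
Reactants: 19 enol triflate; 20 (2E)-3-methylpent-2-en-4-yn-1-ol
Product: 21 (2E)-5-[(4R)-4-(tert-butyldimethylsilyloxy)-2,6,6-trimethylcyclohex-1-en-1-yl]-3-methylpent-2-en-4-yn-1-ol
Conditions: Pd(PPh3)4 (5 mol%), CuI (10 mol%), iPr2NH, DMF, rt → 50 °C
Reagents that add atoms: (2E)-3-methylpent-2-en-4-yn-1-ol C#C/C(C)=C/CO
Why: Sonogashira coupling, in which zerovalent palladium inserts into the vinyl C–O bond of the triflate and the copper acetylide is transferred, forges C6'–C7' while tolerating the free allylic alcohol and leaving the bought E alkene untouched.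

Step 13
Reactants: 21 C15 enynol
Product: 22 C15 allylic bromide [(4R)-silyl ether, 9'E]
Conditions: CBr4, PPh3, CH2Cl2, 0 °C
Reagents that add atoms: carbon tetrabromide BrC(Br)(Br)Br
Why: Appel bromination displaces the activated primary allylic oxygen by SN2 under neutral conditions, so the silyl ether, the enyne and the E geometry should persist.

Step 14
Reactants: 22 allylic bromide
Product: 23 C15 tributylphosphonium bromide
Conditions: PBu3, toluene, rt
Reagents that add atoms: tributylphosphine CCCCP(CCCC)CCCC
Why: SN2 quaternisation by the strongly nucleophilic trialkylphosphine, chosen because allylic trialkylphosphonium ylides olefinate with high E selectivity and drift less at the alkene next to the alkyne than triphenyl analogues.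

Step 15
Reactants: 23 C15 phosphonium bromide; 24 (2E,4E,6E)-2,7-dimethylocta-2,4,6-trienedial
Product: 26 (2E,4E,6E,8E,10E)-13-[(4R)-4-(tert-butyldimethylsilyloxy)-2,6,6-trimethylcyclohex-1-en-1-yl]-2,7,11-trimethyltrideca-2,4,6,8,10-pentaen-12-ynal, via tributylphosphonium ylide 25 (not isolated)
Conditions: 24 (3 equiv), NaOMe, CH2Cl2–MeOH, 0 °C → rt, dark
Reagents that add atoms: (2E,4E,6E)-2,7-dimethylocta-2,4,6-trienedial O=C/C(C)=C/C=C/C=C(C)/C=O
Why: Wittig olefination in which an excess of the symmetrical dialdehyde limits double condensation, the longer product aldehyde is less electrophilic, and the trialkylphosphonium ylide should give the E C11'=C12' bond.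

Step 16
Reactants: 26 C25 aldehyde
Product: 27 C25 polyenynol (C12 carbinol)
Conditions: NaBH4, MeOH–CH2Cl2, 0 °C
Reagents that add atoms: none
Why: Borohydride 1,2-reduction of a polyenal to the polyenol, a routine apocarotenal operation that touches neither the alkyne nor the silyl ether.

Step 17
Reactants: 27 C25 polyenynol
Product: 28 C25 triphenylphosphonium bromide (phosphorus on C12)
Conditions: PPh3·HBr, CH2Cl2, 0 °C → rt, dark
Reagents that add atoms: triphenylphosphine hydrobromide [Br-].c1ccc(cc1)[PH+](c1ccccc1)c1ccccc1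
Why: Direct phosphonium salt formation from an allylic polyenol runs through the delocalised polyenyl cation, which phosphorus captures at its primary terminus, and the aprotic solvent and low temperature should spare the secondary silyl ether.

Step 18
Reactants: 28 C25 phosphonium bromide; 15 ring B C15 dienal
Product: 30 3'-O-tert-butyldimethylsilyl ether of the target, via triphenylphosphonium ylide 29 (not isolated)
Conditions: NaOMe, CH2Cl2–MeOH, 0 °C → rt, dark; then EtOAc, 40 °C (11Z → 11E)
Reagents that add atoms: none
Why: Wittig olefination of a semi-stabilised polyenyl ylide with a dienal tolerates the free tertiary hydroxyls, and any 11Z isomer is a sterically hindered cis alkene (H10 against the C13 methyl) that should relax to E on gentle warming, well below the temperature at which the unhindered C9' alkene moves.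

Step 19
Reactants: 30 silyl ether
Product: 31 (3'R,5R,6R)-7',8'-didehydro-5,6-dihydro-β,β-carotene-3',5,6-triol (target)
Conditions: Bu4NF, THF, 0 °C → rt, dark
Reagents that add atoms: none
Why: Fluoride-induced desilylation under non-acidic conditions is required because the tertiary C6 hydroxyl is allylic to the polyene and would ionise in acid, and it involves no stereocentre or alkene.

Compound list
1 | β-cyclocitral | CC1=C(C=O)C(C)(C)CCC1 | starting material
2 | β-cyclogeraniol | CC1=C(CO)C(C)(C)CCC1 | intermediate
3 | tert-butyl hydroperoxide | CC(C)(C)OO | starting material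
4 | [(1S,6S)-2,2,6-trimethyl-7-oxabicyclo[4.1.0]heptan-1-yl]methanol | OC[C@]12O[C@@]1(C)CCCC2(C)C | intermediate
5 | di-tert-butyl dicarbonate | CC(C)(C)OC(=O)OC(=O)OC(C)(C)C | starting material
6 | tert-butyl [(1S,6S)-2,2,6-trimethyl-7-oxabicyclo[4.1.0]heptan-1-yl]methyl carbonate | CC(C)(C)OC(=O)OC[C@]12O[C@@]1(C)CCCC2(C)C | intermediate
7 | 2-tert-butoxy-1,3-dioxan-2-ylium ion cis-fused to ring B, O6 bound to BF3 (zwitterion) | CC(C)(C)O[C+]1OC[C@@]2(O[B-](F)(F)F)C(C)(C)CCC[C@@]2(C)O1 | intermediate
8 | (4aS,8aR)-4a-hydroxy-5,5,8a-trimethylhexahydro-4H-benzo[d][1,3]dioxin-2-one | O=C1OC[C@@]2(O)C(C)(C)CCC[C@@]2(C)O1 | intermediate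
9 | (1S,2R)-1-(hydroxymethyl)-2,6,6-trimethylcyclohexane-1,2-diol | OC[C@@]1(O)C(C)(C)CCC[C@@]1(C)O | intermediate
10 | (1R,2R)-1,2-dihydroxy-2,6,6-trimethylcyclohexane-1-carbaldehyde | O=C[C@@]1(O)C(C)(C)CCC[C@@]1(C)O | intermediate
11 | ethyl (2E)-4-(diethoxyphosphoryl)-3-methylbut-2-enoate | CCOC(=O)/C=C(C)/CP(=O)(OCC)OCC | starting material
12 | lithium salt of the carbanion of 11 | [Li+].CCOC(=O)/C=C(C)/[CH-]P(=O)(OCC)OCC | intermediate
13 | ethyl (2E,4E)-5-[(1R,2R)-1,2-dihydroxy-2,6,6-trimethylcyclohexyl]-3-methylpenta-2,4-dienoate | CCOC(=O)/C=C(C)/C=C/[C@@]1(O)C(C)(C)CCC[C@@]1(C)O | intermediate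
14 | (1R,2R)-1-[(1E,3E)-5-hydroxy-3-methylpenta-1,3-dien-1-yl]-2,6,6-trimethylcyclohexane-1,2-diol | OC/C=C(C)/C=C/[C@@]1(O)C(C)(C)CCC[C@@]1(C)O | intermediate
15 | (2E,4E)-5-[(1R,2R)-1,2-dihydroxy-2,6,6-trimethylcyclohexyl]-3-methylpenta-2,4-dienal | O=C/C=C(C)/C=C/[C@@]1(O)C(C)(C)CCC[C@@]1(C)O | intermediate
16 | (4R,6R)-4-hydroxy-2,2,6-trimethylcyclohexanone (actinol) | C[C@H]1C(=O)C(C)(C)C[C@H](O)C1 | starting material
17 | (4R,6R)-4-(tert-butyldimethylsilyloxy)-2,2,6-trimethylcyclohexanone | C[C@H]1C(=O)C(C)(C)C[C@H](O[Si](C)(C)C(C)(C)C)C1 | intermediate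
18 | lithium enolate of 17 | [Li+].CC1=C([O-])C(C)(C)C[C@H](O[Si](C)(C)C(C)(C)C)C1 | intermediate
19 | (4R)-4-(tert-butyldimethylsilyloxy)-2,6,6-trimethylcyclohex-1-en-1-yl trifluoromethanesulfonate | CC1=C(OS(=O)(=O)C(F)(F)F)C(C)(C)C[C@H](O[Si](C)(C)C(C)(C)C)C1 | intermediate
20 | (2E)-3-methylpent-2-en-4-yn-1-ol | C#C/C(C)=C/CO | starting material
21 | (2E)-5-[(4R)-4-(tert-butyldimethylsilyloxy)-2,6,6-trimethylcyclohex-1-en-1-yl]-3-methylpent-2-en-4-yn-1-ol | CC1=C(C#C/C(C)=C/CO)C(C)(C)C[C@H](O[Si](C)(C)C(C)(C)C)C1 | intermediate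
22 | (E)-allylic bromide derived from 21 | CC1=C(C#C/C(C)=C/CBr)C(C)(C)C[C@H](O[Si](C)(C)C(C)(C)C)C1 | intermediate
23 | tributylphosphonium bromide derived from 22 | CC1=C(C#C/C(C)=C/C[P+](CCCC)(CCCC)CCCC)C(C)(C)C[C@H](O[Si](C)(C)C(C)(C)C)C1.[Br-] | intermediate
24 | (2E,4E,6E)-2,7-dimethylocta-2,4,6-trienedial | O=C/C(C)=C/C=C/C=C(C)/C=O | starting material
25 | tributylphosphonium ylide of 23 | CC1=C(C#C/C(C)=C/C=P(CCCC)(CCCC)CCCC)C(C)(C)C[C@H](O[Si](C)(C)C(C)(C)C)C1 | intermediate
26 | all-E C25 acetylenic aldehyde (aldehyde carbon C12), 3'R silyl ether | CC1=C(C#C/C(C)=C/C=C/C(C)=C/C=C/C=C(C)/C=O)C(C)(C)C[C@H](O[Si](C)(C)C(C)(C)C)C1 | intermediate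
27 | all-E C25 acetylenic alcohol | CC1=C(C#C/C(C)=C/C=C/C(C)=C/C=C/C=C(C)/CO)C(C)(C)C[C@H](O[Si](C)(C)C(C)(C)C)C1 | intermediate
28 | all-E C25 triphenylphosphonium bromide | CC1=C(C#C/C(C)=C/C=C/C(C)=C/C=C/C=C(C)/C[P+](c2ccccc2)(c2ccccc2)c2ccccc2)C(C)(C)C[C@H](O[Si](C)(C)C(C)(C)C)C1.[Br-] | intermediate
29 | triphenylphosphonium ylide of 28 | CC1=C(C#C/C(C)=C/C=C/C(C)=C/C=C/C=C(C)/C=P(c2ccccc2)(c2ccccc2)c2ccccc2)C(C)(C)C[C@H](O[Si](C)(C)C(C)(C)C)C1 | intermediate
30 | (3'R,5R,6R)-3'-(tert-butyldimethylsilyloxy)-7',8'-didehydro-5,6-dihydro-β,β-carotene-5,6-diol | CC1=C(C#C/C(C)=C/C=C/C(C)=C/C=C/C=C(C)/C=C/C=C(C)/C=C/[C@@]2(O)C(C)(C)CCC[C@@]2(C)O)C(C)(C)C[C@H](O[Si](C)(C)C(C)(C)C)C1 | intermediate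
31 | (3'R,5R,6R)-7',8'-didehydro-5,6-dihydro-β,β-carotene-3',5,6-triol | CC1=C(C#C/C(C)=C/C=C/C(C)=C/C=C/C=C(C)/C=C/C=C(C)/C=C/[C@@]2(O)C(C)(C)CCC[C@@]2(C)O)C(C)(C)C[C@H](O)C1 | target

Total steps: 19. Longest linear sequence: 11 steps (steps 1–9, 18 and 19, from β-cyclocitral). The ring A branch (steps 10–17) joins at step 18.

Steps most likely to fail

Risk 1, step 4. Capture by the weakly nucleophilic carbonate carbonyl may be outrun by semipinacol ring contraction or by proton loss at the developing C5 cation.
- The fallback changes the internal nucleophile and sets out from 4.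
- Phenyl isocyanate (pyridine, CH2Cl2) gives the phenylurethane F1. Its much more electron-rich carbonyl oxygen needs no cation expulsion and should close on C5 under a milder activator (Et2AlCl, CH2Cl2, −78 °C), again anti and 6-endo.
- This gives the cyclic N-phenyl iminocarbonate F2.
- Dilute aqueous acid in THF hydrolyses the C=N bond, and the route is rejoined at 8.

Risk 2, step 7. Addition of the bulky phosphonate anion to an aldehyde flanked by three fully substituted carbons may be slow. That would leave time for base-induced retro-aldol opening of the C5–C6 bond or an α-ketol shift.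
- The fallback replaces carbonyl olefination under base by a neutral two-stage vinylation and sets out from 10.
- Takai iodoolefination (CrCl2, CHI3, THF, 0 °C; a small carbenoid of divalent chromium origin that tolerates hydroxyls) gives the (E)-vinyl iodide F3.
- F3 is joined by Stille coupling (Pd2(dba)3, AsPh3, NMP, rt) to ethyl (E)-3-(tributylstannyl)but-2-enoate F4, made by stannylcupration of ethyl but-2-ynoate at −78 °C.
- Both alkene geometries are retained, and the route is rejoined at 13.

Risk 3, step 18. E/Z control at the new C11=C12 bond may be poor, and the C9' alkene next to the alkyne may drift toward Z during any equilibration used to correct it.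
- The fallback moves from a phosphonium ylide to a phosphonate carbanion and sets out from 27.
- Appel bromination at −30 °C (CBr4, PPh3, 2,6-lutidine) gives the C25 allylic bromide F5, which is used crude.
- Michaelis–Becker substitution with NaP(O)(OEt)2 in THF at −20 °C gives the diethyl C25 phosphonate F6.
- Horner–Wadsworth–Emmons reaction of F6 (KN(SiMe3)2, THF, −78 °C) with 15 should form the E alkene directly, without a later isomerisation, and the route is rejoined at 30.

Further compounds
F1 | step 4 | [(1S,6S)-2,2,6-trimethyl-7-oxabicyclo[4.1.0]heptan-1-yl]methyl N-phenylcarbamate | O=C(Nc1ccccc1)OC[C@]12O[C@@]1(C)CCCC2(C)C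
F2 | step 4 | (4aS,8aR)-4a-hydroxy-5,5,8a-trimethyl-2-(phenylimino)hexahydro-4H-benzo[d][1,3]dioxine | c1ccccc1N=C1OC[C@@]2(O)C(C)(C)CCC[C@@]2(C)O1
F3 | step 7 | (1R,2R)-1-[(E)-2-iodoethenyl]-2,6,6-trimethylcyclohexane-1,2-diol | I/C=C/[C@@]1(O)C(C)(C)CCC[C@@]1(C)O
F4 | step 7 | ethyl (E)-3-(tributylstannyl)but-2-enoate | CCCC[Sn](CCCC)(CCCC)/C(C)=C/C(=O)OCC
F5 | step 18 | all-E C25 acetylenic allylic bromide (bromine on C12), 3'R silyl ether | CC1=C(C#C/C(C)=C/C=C/C(C)=C/C=C/C=C(C)/CBr)C(C)(C)C[C@H](O[Si](C)(C)C(C)(C)C)C1
F6 | step 18 | all-E diethyl C25 phosphonate (phosphorus on C12), 3'R silyl ether | CC1=C(C#C/C(C)=C/C=C/C(C)=C/C=C/C=C(C)/CP(=O)(OCC)OCC)C(C)(C)C[C@H](O[Si](C)(C)C(C)(C)C)C1
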